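**Retrosynthetic overview**
- The last step closes C6–C7: a photoredox/chromium allylation of a C6 enal by a C7 (Z)-2-(bromomethyl)enoate, followed by lactonization. This forms the ten-membered carbocycle (ring B) and the cis-fused α-methylene lactone (ring C) together.
- The bromomethyl enoate comes from a C7 aldehyde (Baylis–Hillman reaction with methyl acrylate, then SN2′ bromination). The C8 methacrylate comes from Mitsunobu inversion of a C8 carbinol.
- The 3(2H)-furanone (ring A, formed first) comes from acetylide addition to a sugar lactone carbonyl and amine-mediated cyclization of the resulting α′-hydroxy ynone.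
- 2-C-Methyl-D-ribono-1,4-lactone supplies C1 and C7–C10 (C9 and C10 as bought, C8 inverted once). (Z)-3-Methylpent-2-en-4-yn-1-ol supplies C2–C6 and C15 with the Z-alkene. C6 and C7 are set by the substrate in the ring closure.

Assumption: germacrane numbering (C1–C15) is used for all compounds, and both building blocks named above are taken as commercial.

**Route**

Step 1
Reactants: 1 2-C-methyl-D-ribono-1,4-lactone
Product: 2 3,5-bis-O-triethylsilyl-2-C-methyl-D-ribono-1,4-lactone
Conditions: TESCl (2.2 equiv), imidazole, DMF, 0 °C to rt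
Reagents that add atoms: chlorotriethylsilane (TESCl), CC[Si](Cl)(CC)CC
Why: Silyl ether formation takes the primary and the secondary hydroxyl, while the tertiary α-hydroxyl next to the lactone carbonyl is too hindered and stays free for the later furanone closure; no stereocenter is touched.

Step 2
Reactants: 3 (Z)-3-methylpent-2-en-4-yn-1-ol
Product: 4 (Z)-5-(tert-butyldimethylsilyloxy)-3-methylpent-3-en-1-yne
Conditions: TBSCl, imidazole, CH2Cl2, 0 °C to rt
Reagents that add atoms: tert-butyldimethylsilyl chloride (TBSCl), CC(C)(C)[Si](C)(C)Cl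
Why: Standard silyl ether formation; the C6 oxygen must be blocked because a free (Z)-enynol would close to a furan by oxa-Michael addition once the ynone exists, and TBS (unlike TES) survives the Swern step.

Step 3
Reactants: 2 3,5-bis-O-triethylsilyl-2-C-methyl-D-ribono-1,4-lactone, 4 (Z)-5-(tert-butyldimethylsilyloxy)-3-methylpent-3-en-1-yne
Product: 8 furanone alcohol (8R,9R,10R; free C8–OH), via lithium acetylide 5 (not isolated), via lactol 6 (not isolated), via enaminone 7 (not isolated)
Conditions: 4 (2.3 equiv), n-BuLi (2.2 equiv), THF, −78 °C; 2, −78 to −40 °C; AcOH, −78 °C; crude in EtOH, Et2NH, rt; then AcOH, rt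
Reagents that add atoms: none
Why: Acetylide addition to a γ-lactone stops at the hemiketal (one extra equivalent covers the free tertiary OH); Et2NH then adds to the ring-opened ynone (aza-Michael) and the C10 hydroxyl displaces the amine by addition–elimination (the classical α′-hydroxy ynone to 3(2H)-furanone synthesis), only the five-membered ring being possible because the C9 oxygen is silylated, and C8–C10 and the Z-alkene are untouched.

Step 4
Reactants: 8 furanone alcohol (8R,9R,10R), 9 methacrylic acid
Product: 10 C8 methacrylate (8S,9R,10R)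
Conditions: PPh3, DIAD, toluene, 0 °C to rt (BHT trace)
Reagents that add atoms: none
Why: Mitsunobu esterification displaces the C8 oxyphosphonium by methacrylate with clean SN2 inversion (8R to 8S), which corrects the one sugar stereocenter that does not match the target and installs the ester in the same operation.

Step 5
Reactants: 10 C8 methacrylate (8S,9R,10R)
Product: 11 C7 aldehyde
Conditions: (COCl)2, DMSO, CH2Cl2, −78 to −40 °C; Et3N, −78 to 0 °C
Reagents that add atoms: none
Why: Under Swern conditions a primary TES ether is cleaved and oxidized directly to the aldehyde while the secondary TES and the TBS ether survive (known one-pot desilylation–oxidation); keeping the base step cold protects the α-acyloxy center C8.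

Step 6
Reactants: 11 C7 aldehyde, 12 methyl acrylate
Product: 13 Baylis–Hillman alcohol (C7 epimers)
Conditions: DABCO (1 equiv), methyl acrylate (10 equiv, neat), MeOH (3 equiv), rt
Reagents that add atoms: none
Why: Morita–Baylis–Hillman reaction, fast with an electron-poor α-oxygenated aldehyde; the new C7 carbinol center need not be controlled because it becomes sp2 in step 7.

Step 7
Reactants: 13 Baylis–Hillman alcohol (C7 epimers)
Product: 14 (Z)-2-(bromomethyl)enoate
Conditions: NBS, Me2S, CH2Cl2, −20 to 0 °C
Reagents that add atoms: N-bromosuccinimide (NBS), O=C1CCC(=O)N1Br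
Why: Corey–Kim-type activation of the Baylis–Hillman alcohol and bromide attack with allylic transposition (SN2′) give the thermodynamically preferred (Z)-2-(bromomethyl)enoate, with C8 cis to CH2Br.

Step 8
Reactants: 14 (Z)-2-(bromomethyl)enoate
Product: 15 bromo diol (free C6–OH and C9–OH)
Conditions: 48% aq. HF, MeCN, 0 °C
Reagents that add atoms: none
Why: Acidic, non-nucleophilic desilylation removes the primary allylic TBS and the secondary TES ether without touching the allylic bromide, the esters or the furanone.

Step 9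
Reactants: 15 bromo diol
Product: 16 bromo enal
Conditions: MnO2, CH2Cl2, rt, dark
Reagents that add atoms: none
Why: MnO2 oxidizes only the allylic primary alcohol (not the C9 secondary alcohol) to the (Z)-enal, which is used at once.

Step 10
Reactants: 16 bromo enal
Product: 18 target CNP0252578.4 (6S,7S,8S,9R,10R), via hydroxy ester 17 (not isolated)
Conditions: CrCl3(THF)3 (20 mol%), 4CzIPN (2 mol%), Hantzsch ester (1.5 equiv), DMF (2 mM), 450 nm LEDs, rt; aq. NaHCO3 work-up
Reagents that add atoms: none
Why: Proposed new method: the excited photocatalyst is quenched by the Hantzsch ester and its radical anion reduces trivalent to divalent chromium, which turns the allylic bromide (bromine abstraction, then radical capture) into a (Z)-2-(methoxycarbonyl)allylchromium species that adds to the tethered enal through a closed chair (Zimmerman–Traxler) transition state; the Z-geometry puts C8 axial and the short tether forces C5 equatorial, so the syn adduct forms and lactonizes to the cis-fused lactone (6S), while C7 (S) follows from C8 because the tether holds C9 gauche to the forming bond and the C8–O bond sits inside rather than anti to it (inside-alkoxy effect, reinforced by O–Cr coordination); protonation by the Hantzsch pyridinium releases chromium for turnover, and photosensitized E/Z equilibration of the enal is harmless because only the Z-isomer can cyclize; closest known reactions are the intermolecular dual photoredox/chromium allylation of aldehydes, photoredox titanium Barbier allylations with allyl bromides, and stoichiometric CrCl2 or Zn Barbier cyclizations of 2-(bromomethyl)enoates, none of which has been shown as a catalytic photochemical macrocyclization with lactone formation.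

**Compound list**

1 | 2-C-methyl-D-ribono-1,4-lactone, (3R,4R,5R)-3,4-dihydroxy-5-(hydroxymethyl)-3-methyloxolan-2-one | O=C1O[C@H](CO)[C@@H](O)[C@@]1(C)O | starting material
2 | 3,5-bis-O-(triethylsilyl)-2-C-methyl-D-ribono-1,4-lactone (tertiary 2-OH free) | O=C1O[C@H](CO[Si](CC)(CC)CC)[C@@H](O[Si](CC)(CC)CC)[C@@]1(C)O | intermediate
3 | (Z)-3-methylpent-2-en-4-yn-1-ol | C#C/C(C)=C\CO | starting material
4 | (Z)-5-(tert-butyldimethylsilyloxy)-3-methylpent-3-en-1-yne | C#C/C(C)=C\CO[Si](C)(C)C(C)(C)C | intermediate
5 | lithium acetylide of 4 | [Li]C#C/C(C)=C\CO[Si](C)(C)C(C)(C)C | intermediate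
6 | lactol, (3R,4R,5R)-2-[(Z)-5-(tert-butyldimethylsilyloxy)-3-methylpent-3-en-1-yn-1-yl]-3-methyl-4-(triethylsilyloxy)-5-[(triethylsilyloxy)methyl]oxolane-2,3-diol, both C2 anomers | OC1(C#C/C(C)=C\CO[Si](C)(C)C(C)(C)C)O[C@H](CO[Si](CC)(CC)CC)[C@@H](O[Si](CC)(CC)CC)[C@@]1(C)O | intermediate
7 | open-chain enaminone (8R,9R,10R): C1 ketone, C2=C3 bearing NEt2 on C3, (Z)-C4=C5, C6 OTBS, C7 and C9 OTES, free C8 and C10 hydroxyls | CCN(CC)C(/C(C)=C\CO[Si](C)(C)C(C)(C)C)=CC(=O)[C@](C)(O)[C@H](O[Si](CC)(CC)CC)[C@H](O)CO[Si](CC)(CC)CC | intermediate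
8 | (2R)-2-[(1R,2R)-2-hydroxy-1,3-bis(triethylsilyloxy)propyl]-2-methyl-5-[(Z)-4-(tert-butyldimethylsilyloxy)but-2-en-2-yl]furan-3(2H)-one (8R,9R,10R) | CC[Si](CC)(CC)OC[C@@H](O)[C@@H](O[Si](CC)(CC)CC)[C@@]1(C)OC(/C(C)=C\CO[Si](C)(C)C(C)(C)C)=CC1=O | intermediate
9 | methacrylic acid | C=C(C)C(=O)O | starting material
10 | (1R,2S)-1-[(2R)-2-methyl-3-oxo-5-[(Z)-4-(tert-butyldimethylsilyloxy)but-2-en-2-yl]-2,3-dihydrofuran-2-yl]-1,3-bis(triethylsilyloxy)propan-2-yl 2-methylprop-2-enoate (8S,9R,10R) | CC[Si](CC)(CC)OC[C@H](OC(=O)C(C)=C)[C@@H](O[Si](CC)(CC)CC)[C@@]1(C)OC(/C(C)=C\CO[Si](C)(C)C(C)(C)C)=CC1=O | intermediate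
11 | (2R,3R)-1-oxo-3-[(2R)-2-methyl-3-oxo-5-[(Z)-4-(tert-butyldimethylsilyloxy)but-2-en-2-yl]-2,3-dihydrofuran-2-yl]-3-(triethylsilyloxy)propan-2-yl 2-methylprop-2-enoate (C8 is R by priority change only; same spatial arrangement as in 10) | O=C[C@H](OC(=O)C(C)=C)[C@@H](O[Si](CC)(CC)CC)[C@@]1(C)OC(/C(C)=C\CO[Si](C)(C)C(C)(C)C)=CC1=O | intermediate
12 | methyl acrylate | C=CC(=O)OC | starting material
13 | methyl (4S,5R)-3-hydroxy-4-(methacryloyloxy)-2-methylidene-5-[(2R)-2-methyl-3-oxo-5-[(Z)-4-(tert-butyldimethylsilyloxy)but-2-en-2-yl]-2,3-dihydrofuran-2-yl]-5-(triethylsilyloxy)pentanoate, both C3 (germacrane C7) epimers | C=C(C(=O)OC)C(O)[C@H](OC(=O)C(C)=C)[C@@H](O[Si](CC)(CC)CC)[C@@]1(C)OC(/C(C)=C\CO[Si](C)(C)C(C)(C)C)=CC1=O | intermediate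
14 | methyl (2Z,4S,5R)-2-(bromomethyl)-4-(methacryloyloxy)-5-[(2R)-2-methyl-3-oxo-5-[(Z)-4-(tert-butyldimethylsilyloxy)but-2-en-2-yl]-2,3-dihydrofuran-2-yl]-5-(triethylsilyloxy)pent-2-enoate | BrC/C(C(=O)OC)=C\[C@H](OC(=O)C(C)=C)[C@@H](O[Si](CC)(CC)CC)[C@@]1(C)OC(/C(C)=C\CO[Si](C)(C)C(C)(C)C)=CC1=O | intermediate
15 | methyl (2Z,4S,5R)-2-(bromomethyl)-5-hydroxy-4-(methacryloyloxy)-5-[(2R)-5-[(Z)-4-hydroxybut-2-en-2-yl]-2-methyl-3-oxo-2,3-dihydrofuran-2-yl]pent-2-enoate | BrC/C(C(=O)OC)=C\[C@H](OC(=O)C(C)=C)[C@@H](O)[C@@]1(C)OC(/C(C)=C\CO)=CC1=O | intermediate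
16 | methyl (2Z,4S,5R)-2-(bromomethyl)-5-hydroxy-4-(methacryloyloxy)-5-[(2R)-2-methyl-3-oxo-5-[(Z)-4-oxobut-2-en-2-yl]-2,3-dihydrofuran-2-yl]pent-2-enoate | BrC/C(C(=O)OC)=C\[C@H](OC(=O)C(C)=C)[C@@H](O)[C@@]1(C)OC(/C(C)=C\C=O)=CC1=O | intermediate
17 | macrocyclic hydroxy ester (6S,7S,8S,9R,10R): ten-membered furanone-bridged ring with C6–OH, C7 bearing the methyl 2-propenoate unit, C8 methacrylate, C9–OH | C=C(C)C(=O)O[C@H]1[C@@H](C(=C)C(=O)OC)[C@@H](O)/C=C(/C)C2=CC(=O)[C@](C)(O2)[C@@H]1O | intermediate
18 | CNP0252578.4, (6S,7S,8S,9R,10R)-9-hydroxy-1-oxo-3,10-epoxygermacra-2,4(Z),11(13)-trien-12,6-olid-8-yl 2-methylprop-2-enoate (cis-fused lactone) | C=C(C)C(=O)O[C@H]1[C@H]2C(=C)C(=O)O[C@H]2/C=C(/C)C2=CC(=O)[C@](C)(O2)[C@@H]1O | target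

**Step count and risks**

Total: 10 steps. Longest linear sequence: 9 steps (from 1 through steps 1 and 3–10; equally from 3 through steps 2–10).

The three steps most likely to fail:

Step 10, the proposed photoredox/chromium ring closure. It may fail through poor chromium turnover, through radical addition to the acrylate units, or through the wrong face at C7; the C7 prediction rests on the inside-alkoxy preference overriding the sterically smaller hydrogen-inside arrangement and is the weakest stereochemical call in the route. The fallback sets out from 16 and replaces the catalytic photochemical radical-to-organometallic relay by a thermal, stoichiometric two-electron Barbier cyclization with activated Zn dust in THF/sat. aq. NH4Cl at high dilution. This is the known way to cis-fused α-methylene lactones in medium rings from ω-formyl (Z)-2-(bromomethyl)enoates. Hydroxy ester 17 is isolated this time and closed with catalytic TsOH in CH2Cl2, coming back to the route at 18. It makes no compound outside the list (none F0).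

Step 4, the Mitsunobu inversion. The C8 carbinol is flanked by two silyloxy-bearing carbons, and the furanone carbonyl could take part as a neighbouring group and give retention or rearranged material. The fallback sets out from 8 and inverts by redox instead of substitution. Dess–Martin periodinane (NaHCO3, CH2Cl2) gives the C8 ketone F1. LiBH(s-Bu)3 in THF at −78 °C reduces it under Felkin–Anh control (C9–OTES anti to hydride) to the 8S alcohol F2; any 8R epimer formed is simply 8 and is recycled. Methacrylic anhydride, Et3N and DMAP in CH2Cl2 then give the ester, coming back to the route at 10.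

Step 6, the Baylis–Hillman reaction. Long exposure of the α-acyloxy aldehyde to DABCO can epimerize C8 or shift the methacrylate onto the new C7 hydroxyl. The fallback sets out from 11 and uses a preformed, non-basic vinyl nucleophile instead of amine catalysis. Methyl propiolate is hydroaluminated with i-Bu2AlH and N-methylmorpholine N-oxide in THF at 0 °C to [1-(methoxycarbonyl)vinyl]diisobutylaluminium F3. Aldehyde 11 is added at −78 °C, and Rochelle-salt work-up gives the same alcohol within minutes, coming back to the route at 13.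

**Further compounds**

F1 | step 4 | C8 ketone, (2R)-2-[(1S)-2-oxo-1,3-bis(triethylsilyloxy)propyl]-2-methyl-5-[(Z)-4-(tert-butyldimethylsilyloxy)but-2-en-2-yl]furan-3(2H)-one | CC[Si](CC)(CC)OCC(=O)[C@@H](O[Si](CC)(CC)CC)[C@@]1(C)OC(/C(C)=C\CO[Si](C)(C)C(C)(C)C)=CC1=O
F2 | step 4 | 8S alcohol, (2R)-2-[(1R,2S)-2-hydroxy-1,3-bis(triethylsilyloxy)propyl]-2-methyl-5-[(Z)-4-(tert-butyldimethylsilyloxy)but-2-en-2-yl]furan-3(2H)-one | CC[Si](CC)(CC)OC[C@H](O)[C@@H](O[Si](CC)(CC)CC)[C@@]1(C)OC(/C(C)=C\CO[Si](C)(C)C(C)(C)C)=CC1=O
F3 | step 6 | [1-(methoxycarbonyl)vinyl]diisobutylaluminium | C=C(C(=O)OC)[Al](CC(C)C)CC(C)C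
F0 | step 10 | none | none
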